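The benzene ring, with its side-chain carbon C1 and oxygens at C3 and C5 all mutually meta, is a tetraketide pattern and is cut at the C1–C2 bond, C2 being the ring CH that carries a carboxyl until late. One operation, an amine-triggered aldol of a diketo-dioxinone followed by loss of water, makes this bond, closes the carbocycle and aromatizes it, leaving the oxygen para to the masked carboxyl free (future OMe) and the ortho oxygen locked in an acetonide (future OH). The precursor is a 2,4-dioxoheptadecyl chain on C6 of a 2,2-dimethyl-1,3-dioxin-4-one; its chain C6 oxygen is a TIPS ether, preferred to TBS for stability to acid and hot alkali, and its C12 oxygen a benzyl ether.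

Key step: step 11

Remark: in the Why lines, chain atoms are numbered as in the name of the compound under discussion.

Step 1
Reactants: 1 (S)-oct-1-yn-3-ol
Product: 2 (S)-3-(benzyloxy)oct-1-yne
Conditions: NaH, BnBr, n-Bu4NI (cat.), THF, 0 °C to rt
Reagents that add atoms: benzyl bromide, BrCc1ccccc1
Why: Williamson ether synthesis: one equivalent of NaH deprotonates only the hydroxyl, the alkoxide displaces bromide by SN2 under iodide catalysis, and no bond at the C3 stereocenter is broken, so its S configuration is retained.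

Step 2
Reactants: 2 (S)-3-(benzyloxy)oct-1-yne; 3 ethylene oxide
Product: 4 (S)-5-(benzyloxy)dec-3-yn-1-ol
Conditions: n-BuLi, THF, −78 °C; BF3·OEt2, then ethylene oxide, −78 °C; H2O
Reagents that add atoms: none
Why: Epoxide opening by a lithium acetylide under BF3 activation (Yamaguchi–Hirao alkynylation): n-BuLi removes only the terminal alkyne proton at −78 °C and the alkynyl nucleophile opens the activated oxirane by SN2, adding the hydroxyethyl unit without touching the propargylic stereocenter.

Step 3
Reactants: 4 (S)-5-(benzyloxy)dec-3-yn-1-ol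
Product: 5 (S)-5-(benzyloxy)decan-1-ol
Conditions: H2 (1 atm), PtO2 (cat.), EtOAc, rt
Reagents that add atoms: none
Why: Heterogeneous catalytic hydrogenation: platinum saturates the triple bond in a neutral solvent but is a poor catalyst for hydrogenolysis of benzylic or propargylic C–O bonds and for double-bond migration, so the benzyl ether and the C5 configuration should survive.

Step 4
Reactants: 5 (S)-5-(benzyloxy)decan-1-ol
Product: 6 (S)-5-(benzyloxy)-1-iododecane
Conditions: I2, PPh3, imidazole, CH2Cl2, 0 °C to rt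
Reagents that add atoms: iodine, II
Why: Appel-type iodination: the primary alcohol is activated as an alkoxyphosphonium ion and displaced by iodide in an SN2 step, while the secondary benzyl ether is inert.

Step 5
Reactants: 7 methyl acetoacetate; 6 (S)-5-(benzyloxy)-1-iododecane
Product: 8 methyl (S)-9-(benzyloxy)-3-oxotetradecanoate
Conditions: 7 (excess), NaH, THF, 0 °C; n-BuLi, 0 °C; then 6, 0 °C to rt; dilute HCl
Reagents that add atoms: none
Why: Acetoacetate dianion γ-alkylation: the dianion formed with NaH then n-BuLi reacts at its more basic terminal carbon with the unhindered primary iodide by SN2, giving the chain-extended β-keto ester.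

Step 6
Reactants: 8 methyl (S)-9-(benzyloxy)-3-oxotetradecanoate
Product: 9 methyl (3R,9S)-9-(benzyloxy)-3-hydroxytetradecanoate
Conditions: H2 (50 atm), RuCl2[(R)-BINAP] (cat.), MeOH, 50 °C
Reagents that add atoms: none
Why: Noyori asymmetric hydrogenation: the β-keto ester chelates the divalent ruthenium centre through both carbonyls and the (R)-BINAP ligand directs hydride to the ketone face that gives the 3R alcohol, the sense established for alkyl β-keto esters, so C3 is set by catalyst control while C9 and the benzyl ether are untouched.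

Step 7
Reactants: 9 methyl (3R,9S)-9-(benzyloxy)-3-hydroxytetradecanoate
Product: 10 methyl (3R,9S)-9-(benzyloxy)-3-(triisopropylsilyloxy)tetradecanoate
Conditions: TIPSOTf, 2,6-lutidine, CH2Cl2, 0 °C to rt
Reagents that add atoms: triisopropylsilyl trifluoromethanesulfonate, CC(C)[Si](C(C)C)(C(C)C)OS(=O)(=O)C(F)(F)F
Why: Silylation of a secondary alcohol with a silyl triflate and a hindered pyridine base, conditions too weakly basic to cause retro-aldol cleavage or β-elimination of the β-hydroxy ester.

Step 8
Reactants: 10 methyl (3R,9S)-9-(benzyloxy)-3-(triisopropylsilyloxy)tetradecanoate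
Product: 11 (3R,9S)-9-(benzyloxy)-N-methoxy-N-methyl-3-(triisopropylsilyloxy)tetradecanamide
Conditions: MeNH(OMe)·HCl, i-PrMgCl, THF, −20 to 0 °C
Reagents that add atoms: N,O-dimethylhydroxylamine hydrochloride, CNOC.Cl
Why: Weinreb amide formation by aminolysis of the ester with the chloromagnesium amide of N,O-dimethylhydroxylamine, which is nucleophilic but too weakly basic at low temperature to eliminate the β-silyloxy group.

Step 9
Reactants: 12 2,2,6-trimethyl-4H-1,3-dioxin-4-one
Product: 13 2,2-dimethyl-6-(2-oxopropyl)-4H-1,3-dioxin-4-one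
Conditions: LiN(SiMe3)2, THF, −78 °C; AcCl (0.5 equiv), −78 °C; dilute HCl
Reagents that add atoms: acetyl chloride, CC(Cl)=O
Why: γ-C-Acylation of a vinylogous ester dienolate (a Claisen-type condensation): the amide base removes a proton from the C6 methyl, the lithium dienolate is acylated at that carbon, and half of the dienolate serves as base for the more acidic product, hence the half equivalent of AcCl.

Step 10
Reactants: 13 2,2-dimethyl-6-(2-oxopropyl)-4H-1,3-dioxin-4-one; 11 (3R,9S)-9-(benzyloxy)-N-methoxy-N-methyl-3-(triisopropylsilyloxy)tetradecanamide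
Product: 14 6-[(6R,12S)-12-(benzyloxy)-2,4-dioxo-6-(triisopropylsilyloxy)heptadecyl]-2,2-dimethyl-4H-1,3-dioxin-4-one
Conditions: 13 (2 equiv), LiN(i-Pr)2 (4 equiv), THF, −78 °C; then 11, −78 to −30 °C; AcOH
Reagents that add atoms: none
Why: Claisen-type acylation of a ketone dianion with a Weinreb amide: the lithium amide ionizes first the doubly activated methylene and then the terminal methyl of 13, the dianion reacts at the terminal carbon, and the chelated tetrahedral intermediate prevents over-addition until the quench.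

Step 11
Reactants: 14 6-[(6R,12S)-12-(benzyloxy)-2,4-dioxo-6-(triisopropylsilyloxy)heptadecyl]-2,2-dimethyl-4H-1,3-dioxin-4-one
Product: 16 5-[(2R,8S)-8-(benzyloxy)-2-(triisopropylsilyloxy)tridecyl]-7-hydroxy-2,2-dimethyl-4H-1,3-benzodioxin-4-one, via cyclic aldol carbinol 15 (not isolated)
Conditions: Et3N, CH2Cl2, rt; then AcOH, rt
Reagents that add atoms: none
Why: Et3N reversibly removes a proton from the chain C1 methylene of 14, which is flanked by the dioxinone and the C2 ketone; the resulting dienolate attacks the C4 ketone through dioxinone C5 to give carbinol 15, and E1cB loss of water followed by enolization of the C2 ketone, completed by AcOH, should deliver the arene. The closest known reaction type is the amine-mediated aldol aromatization of diketo-dioxinones to acetonide-protected β-resorcylates, a laboratory version of polyketide cyclization. The one ring formed, the benzene carbocycle, closes in the 6-(enolexo)-exo-trig aldol mode. No stereocenter is created in the product, because the carbinol center of 15 disappears on dehydration and the chain centers C6 and C12 lie outside the reacting system. Regioselectivity between cyclization modes is required and is secured by the dioxinone, whose acetal holds the terminal carbonyl as an unreactive vinylogous ester, so that no Claisen or pyranone closure can compete. Chemoselectivity against β-elimination of the silyloxy group is secured by the weak amine base, which ionizes only the doubly activated methylenes and not the C5 position next to C6.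

Step 12
Reactants: 16 5-[(2R,8S)-8-(benzyloxy)-2-(triisopropylsilyloxy)tridecyl]-7-hydroxy-2,2-dimethyl-4H-1,3-benzodioxin-4-one
Product: 17 5-[(2R,8S)-8-(benzyloxy)-2-(triisopropylsilyloxy)tridecyl]-7-methoxy-2,2-dimethyl-4H-1,3-benzodioxin-4-one
Conditions: MeI, K2CO3, acetone, rt to 40 °C
Reagents that add atoms: iodomethane, CI
Why: Williamson O-methylation of the only free phenol, the 7-hydroxyl para to the lactone carbonyl; the other ring oxygen is held in the acetonide, so the site of methylation is unambiguous.

Step 13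
Reactants: 17 5-[(2R,8S)-8-(benzyloxy)-2-(triisopropylsilyloxy)tridecyl]-7-methoxy-2,2-dimethyl-4H-1,3-benzodioxin-4-one
Product: 19 3-[(2R,8S)-8-(benzyloxy)-2-(triisopropylsilyloxy)tridecyl]-5-methoxyphenol, via salicylic acid 18 (not isolated)
Conditions: KOH, dioxane/H2O, 90 °C; then AcOH (to pH 4), 90 °C
Reagents that add atoms: none
Why: Saponification then protodecarboxylation of a salicylic acid: hydroxide opens the aryl ester of the benzodioxinone with loss of acetone to give 18, whose electron-rich ring is protonated at the carboxyl-bearing carbon (ortho to OH, para to OMe) on mild acidification and warming so that CO2 is lost, while the TIPS ether keeps the C2 oxygen from lactonizing.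

Step 14
Reactants: 19 3-[(2R,8S)-8-(benzyloxy)-2-(triisopropylsilyloxy)tridecyl]-5-methoxyphenol
Product: 20 1-(benzyloxy)-3-[(2R,8S)-8-(benzyloxy)-2-(triisopropylsilyloxy)tridecyl]-5-methoxybenzene
Conditions: BnBr, K2CO3, DMF, rt
Reagents that add atoms: benzyl bromide, BrCc1ccccc1
Why: Williamson benzylation: K2CO3 ionizes only the phenol, which is alkylated by BnBr, so that the phenol and the C8 hydroxyl carry the same protecting group.

Step 15
Reactants: 20 1-(benzyloxy)-3-[(2R,8S)-8-(benzyloxy)-2-(triisopropylsilyloxy)tridecyl]-5-methoxybenzene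
Product: 21 (2R,8S)-8-(benzyloxy)-1-[3-(benzyloxy)-5-methoxyphenyl]tridecan-2-ol
Conditions: n-Bu4NF, THF, rt to 40 °C; H2O
Reagents that add atoms: none
Why: Fluoride-induced desilylation driven by the strong Si–F bond; benzyl and methyl ethers are inert and the C2 configuration is unaffected because its C–O bond is not broken.

Step 16
Reactants: 21 (2R,8S)-8-(benzyloxy)-1-[3-(benzyloxy)-5-methoxyphenyl]tridecan-2-ol
Product: 22 (2R,8S)-8-(benzyloxy)-1-[3-(benzyloxy)-5-methoxyphenyl]tridecan-2-yl acetate
Conditions: Ac2O, pyridine, DMAP (cat.), CH2Cl2, rt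
Reagents that add atoms: acetic anhydride, CC(=O)OC(C)=O
Why: DMAP-catalysed acylation of the only free hydroxyl with acetic anhydride, with retention at C2 because only the O–H bond reacts.

Step 17
Reactants: 22 (2R,8S)-8-(benzyloxy)-1-[3-(benzyloxy)-5-methoxyphenyl]tridecan-2-yl acetate
Product: 23 (2R,8S)-8-hydroxy-1-(3-hydroxy-5-methoxyphenyl)tridecan-2-yl acetate
Conditions: H2 (1 atm), Pd/C, EtOAc/EtOH, rt
Reagents that add atoms: none
Why: Palladium-catalysed hydrogenolysis cleaves both benzylic C–O bonds (aryl benzyl ether and secondary alkyl benzyl ether), whereas the acetate sits on a homobenzylic carbon whose C–O bond is not activated, so the target should be obtained directly.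

Compound list
1 | (S)-oct-1-yn-3-ol | CCCCC[C@H](O)C#C | starting material
2 | (S)-3-(benzyloxy)oct-1-yne | CCCCC[C@H](OCc1ccccc1)C#C | intermediate
3 | ethylene oxide | C1CO1 | starting material
4 | (S)-5-(benzyloxy)dec-3-yn-1-ol | CCCCC[C@H](OCc1ccccc1)C#CCCO | intermediate
5 | (S)-5-(benzyloxy)decan-1-ol | CCCCC[C@H](OCc1ccccc1)CCCCO | intermediate
6 | (S)-5-(benzyloxy)-1-iododecane | CCCCC[C@H](OCc1ccccc1)CCCCI | intermediate
7 | methyl acetoacetate | COC(=O)CC(C)=O | starting material
8 | methyl (S)-9-(benzyloxy)-3-oxotetradecanoate | CCCCC[C@H](OCc1ccccc1)CCCCCC(=O)CC(=O)OC | intermediate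
9 | methyl (3R,9S)-9-(benzyloxy)-3-hydroxytetradecanoate | CCCCC[C@H](OCc1ccccc1)CCCCC[C@@H](O)CC(=O)OC | intermediate
10 | methyl (3R,9S)-9-(benzyloxy)-3-(triisopropylsilyloxy)tetradecanoate | CCCCC[C@H](OCc1ccccc1)CCCCC[C@@H](O[Si](C(C)C)(C(C)C)C(C)C)CC(=O)OC | intermediate
11 | (3R,9S)-9-(benzyloxy)-N-methoxy-N-methyl-3-(triisopropylsilyloxy)tetradecanamide | CCCCC[C@H](OCc1ccccc1)CCCCC[C@@H](O[Si](C(C)C)(C(C)C)C(C)C)CC(=O)N(C)OC | intermediate
12 | 2,2,6-trimethyl-4H-1,3-dioxin-4-one | CC1=CC(=O)OC(C)(C)O1 | starting material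
13 | 2,2-dimethyl-6-(2-oxopropyl)-4H-1,3-dioxin-4-one | CC(=O)CC1=CC(=O)OC(C)(C)O1 | intermediate
14 | 6-[(6R,12S)-12-(benzyloxy)-2,4-dioxo-6-(triisopropylsilyloxy)heptadecyl]-2,2-dimethyl-4H-1,3-dioxin-4-one | CCCCC[C@H](OCc1ccccc1)CCCCC[C@H](CC(=O)CC(=O)CC1=CC(=O)OC(C)(C)O1)O[Si](C(C)C)(C(C)C)C(C)C | intermediate
15 | 5-[(2R,8S)-8-(benzyloxy)-2-(triisopropylsilyloxy)tridecyl]-5-hydroxy-2,2-dimethyl-5,6-dihydro-4H-1,3-benzodioxine-4,7(8H)-dione (both C5 epimers) | CCCCC[C@H](OCc1ccccc1)CCCCC[C@H](CC1(O)CC(=O)CC2=C1C(=O)OC(C)(C)O2)O[Si](C(C)C)(C(C)C)C(C)C | intermediate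
16 | 5-[(2R,8S)-8-(benzyloxy)-2-(triisopropylsilyloxy)tridecyl]-7-hydroxy-2,2-dimethyl-4H-1,3-benzodioxin-4-one | CCCCC[C@H](OCc1ccccc1)CCCCC[C@H](Cc1cc(O)cc2OC(C)(C)OC(=O)c12)O[Si](C(C)C)(C(C)C)C(C)C | intermediate
17 | 5-[(2R,8S)-8-(benzyloxy)-2-(triisopropylsilyloxy)tridecyl]-7-methoxy-2,2-dimethyl-4H-1,3-benzodioxin-4-one | CCCCC[C@H](OCc1ccccc1)CCCCC[C@H](Cc1cc(OC)cc2OC(C)(C)OC(=O)c12)O[Si](C(C)C)(C(C)C)C(C)C | intermediate
18 | 2-[(2R,8S)-8-(benzyloxy)-2-(triisopropylsilyloxy)tridecyl]-6-hydroxy-4-methoxybenzoic acid | CCCCC[C@H](OCc1ccccc1)CCCCC[C@H](Cc1cc(OC)cc(O)c1C(O)=O)O[Si](C(C)C)(C(C)C)C(C)C | intermediate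
19 | 3-[(2R,8S)-8-(benzyloxy)-2-(triisopropylsilyloxy)tridecyl]-5-methoxyphenol | CCCCC[C@H](OCc1ccccc1)CCCCC[C@H](Cc1cc(O)cc(OC)c1)O[Si](C(C)C)(C(C)C)C(C)C | intermediate
20 | 1-(benzyloxy)-3-[(2R,8S)-8-(benzyloxy)-2-(triisopropylsilyloxy)tridecyl]-5-methoxybenzene | CCCCC[C@H](OCc1ccccc1)CCCCC[C@H](Cc1cc(OCc2ccccc2)cc(OC)c1)O[Si](C(C)C)(C(C)C)C(C)C | intermediate
21 | (2R,8S)-8-(benzyloxy)-1-[3-(benzyloxy)-5-methoxyphenyl]tridecan-2-ol | CCCCC[C@H](OCc1ccccc1)CCCCC[C@H](Cc1cc(OCc2ccccc2)cc(OC)c1)O | intermediate
22 | (2R,8S)-8-(benzyloxy)-1-[3-(benzyloxy)-5-methoxyphenyl]tridecan-2-yl acetate | CCCCC[C@H](OCc1ccccc1)CCCCC[C@H](Cc1cc(OCc2ccccc2)cc(OC)c1)OC(C)=O | intermediate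
23 | (2R,8S)-8-hydroxy-1-(3-hydroxy-5-methoxyphenyl)tridecan-2-yl acetate | CCCCC[C@H](O)CCCCC[C@H](Cc1cc(O)cc(OC)c1)OC(C)=O | target

Total step count: 17 (16 on the main line plus step 9 for the dioxinone fragment).
Longest linear sequence: 16 steps from 1 (steps 1–8 and 10–17).

Steps most likely to fail

Step 11. The aldol may stall before dehydration, or the base may instead expel the silyloxy group from the β-silyloxy ketone, so that the carbocycle never closes cleanly. The fallback sets out from 14 and returns at 19. Heating 14 with allyl alcohol in toluene at 110 °C should open the dioxinone by retro-[4+2] loss of acetone to an acylketene, trapped as allyl (9R,15S)-15-(benzyloxy)-3,5,7-trioxo-9-(triisopropylsilyloxy)icosanoate F1. Cs2CO3 in THF followed by AcOH should cyclize and aromatize this open triketo ester by the aldol mode to allyl 2-[(2R,8S)-8-(benzyloxy)-2-(triisopropylsilyloxy)tridecyl]-4,6-dihydroxybenzoate F2. One equivalent of MeI with K2CO3 in acetone should methylate only the 4-hydroxyl, because the 6-hydroxyl is hydrogen-bonded to the ester, giving allyl 2-[(2R,8S)-8-(benzyloxy)-2-(triisopropylsilyloxy)tridecyl]-6-hydroxy-4-methoxybenzoate F3. Pd(PPh3)4 with morpholine in THF should remove the allyl group to give acid 18, which is decarboxylated by warming with AcOH to 19. The two ring oxygens are then told apart by hydrogen bonding and no longer by the acetonide.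

Step 10. Proton transfer from the α-methylene of the Weinreb amide to the dianion may outrun acylation, and the amide enolate may then lose silanolate. The fallback sets out from 10 and returns at 14. Reduction of 10 with i-Bu2AlH in CH2Cl2 at −78 °C should give (3R,9S)-9-(benzyloxy)-3-(triisopropylsilyloxy)tetradecanal F4. Aldol addition of the dianion of 13 (LiN(i-Pr)2, THF, −78 °C) to this far more electrophilic partner should give 6-[(6R,12S)-12-(benzyloxy)-4-hydroxy-2-oxo-6-(triisopropylsilyloxy)heptadecyl]-2,2-dimethyl-4H-1,3-dioxin-4-one F5 as a mixture of C4 epimers. Oxidation with Dess–Martin periodinane in CH2Cl2 removes that center and should give 14.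

Step 13. The silyl ether may be lost in hot alkali or during acidification before CO2 has left, in which case the C2 hydroxyl lactonizes onto the carboxyl and decarboxylation is blocked; decarboxylation may also be sluggish. The fallback sets out from 17 and returns at 19. Sodium benzyloxide (NaH, BnOH, THF, 0 °C to rt) should open the benzodioxinone by transesterification with loss of acetone to benzyl 2-[(2R,8S)-8-(benzyloxy)-2-(triisopropylsilyloxy)tridecyl]-6-hydroxy-4-methoxybenzoate F6. Hydrogenolysis over Pd/C in EtOAc with pyridine as additive should cleave the benzyl ester while sparing the alkyl benzyl ether, giving acid 18 under neutral conditions. Warming 18 in toluene with a little AcOH should then give 19 without any exposure to hydroxide.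

Further compounds
F1 | step 11 | allyl (9R,15S)-15-(benzyloxy)-3,5,7-trioxo-9-(triisopropylsilyloxy)icosanoate | CCCCC[C@H](OCc1ccccc1)CCCCC[C@H](CC(=O)CC(=O)CC(=O)CC(=O)OCC=C)O[Si](C(C)C)(C(C)C)C(C)C
F2 | step 11 | allyl 2-[(2R,8S)-8-(benzyloxy)-2-(triisopropylsilyloxy)tridecyl]-4,6-dihydroxybenzoate | CCCCC[C@H](OCc1ccccc1)CCCCC[C@H](Cc1cc(O)cc(O)c1C(=O)OCC=C)O[Si](C(C)C)(C(C)C)C(C)C
F3 | step 11 | allyl 2-[(2R,8S)-8-(benzyloxy)-2-(triisopropylsilyloxy)tridecyl]-6-hydroxy-4-methoxybenzoate | CCCCC[C@H](OCc1ccccc1)CCCCC[C@H](Cc1cc(OC)cc(O)c1C(=O)OCC=C)O[Si](C(C)C)(C(C)C)C(C)C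
F4 | step 10 | (3R,9S)-9-(benzyloxy)-3-(triisopropylsilyloxy)tetradecanal | CCCCC[C@H](OCc1ccccc1)CCCCC[C@@H](O[Si](C(C)C)(C(C)C)C(C)C)CC=O
F5 | step 10 | 6-[(6R,12S)-12-(benzyloxy)-4-hydroxy-2-oxo-6-(triisopropylsilyloxy)heptadecyl]-2,2-dimethyl-4H-1,3-dioxin-4-one (both C4 epimers) | CCCCC[C@H](OCc1ccccc1)CCCCC[C@H](CC(O)CC(=O)CC1=CC(=O)OC(C)(C)O1)O[Si](C(C)C)(C(C)C)C(C)C
F6 | step 13 | benzyl 2-[(2R,8S)-8-(benzyloxy)-2-(triisopropylsilyloxy)tridecyl]-6-hydroxy-4-methoxybenzoate | CCCCC[C@H](OCc1ccccc1)CCCCC[C@H](Cc1cc(OC)cc(O)c1C(=O)OCc1ccccc1)O[Si](C(C)C)(C(C)C)C(C)C
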